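**Retrosynthetic overview**

1. Target 28 comes from triol 27 by a final MnO2 oxidation of the allylic alcohol; the trienyl side chain is built on C3-carbaldehyde 21 by Wittig (22) and Horner–Wadsworth–Emmons (geranylphosphonate 25) olefinations.
2. The oxolane ring of 19 comes from spiro γ-lactone 17, itself from spiro keto lactone 16: C1 is held at the lactone level and C6 at the ketone level through the key step and adjusted afterwards.
3. Key disconnection: the C5–C10 bond of the cyclohexane ring, closed by palladium-hydride hydroalkylation of the 1,3-diene in β-keto lactone 15. This sets the quaternary spiro C5 and C10 and keeps the tetrasubstituted C9 alkene.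
4. Enabling feature: C5 lies between C1 of the oxolane ring and C6 of the cyclohexane ring, which as lactone C=O and ketone make it a 1,3-dicarbonyl carbon acid; C10 is the γ-carbon of the exocyclic C9=C(CH3)CHO enal, so C10–C9–C(CH3) is an allyl unit that a C10=CH diene delivers on H addition.
5. 15 comes from acetyl lactone 14 (epoxide 12 + ethyl acetoacetate 13) and dienyl bromide 11 (enol triflate 4 + alkenylboronate 6). Ring order: lactone (later oxolane) ring in step 9, cyclohexane ring in step 11.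

Key step: step 11

Remark: positions follow 2-oxaspiro[4.5]decane numbering (C1 oxolane CH2, O2, C3 carrying the side chain, spiro C5, carbinol C6, ylidene C9, C10 carrying the hydroxypropyl chain); TBS = tert-butyldimethylsilyl, PMB = 4-methoxybenzyl; acyl lactones 14 and 15 are assumed usable as mixtures of C3 epimers, because this centre becomes the planar enol carbon in step 11.

**Route**

Step 1
Reactants: 1 ethyl propanoate; 2 di-tert-butyl oxalate
Product: 3 4-tert-butyl 1-ethyl 2-methyl-3-oxobutanedioate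
Conditions: LDA (2.1 equiv), THF, −78 °C; then 2, −78 to 0 °C
Reagents that add atoms: none
Why: Crossed Claisen condensation of the lithium enolate of 1 with the non-enolisable, activated oxalate, driven by deprotonation of the product; the methyl-bearing carbon is enolisable and carries no stereochemical information.

Step 2
Reactants: 3 4-tert-butyl 1-ethyl 2-methyl-3-oxobutanedioate
Product: 4 4-tert-butyl 1-ethyl (2Z)-2-methyl-3-(trifluoromethanesulfonyloxy)but-2-enedioate
Conditions: NaH, THF, 0 °C; then PhNTf2, 0 °C to rt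
Reagents that add atoms: N-phenylbis(trifluoromethanesulfonimide), O=S(=O)(N(c1ccccc1)S(=O)(=O)C(F)(F)F)C(F)(F)F
Why: Enol triflate formation from a β-keto ester; the six-membered sodium chelate between the enolate oxygen and the ethyl ester carbonyl should place OTf cis to CO2Et, which fixes the later tetrasubstituted alkene geometry.

Step 3
Reactants: 5 tert-butyl(but-3-yn-1-yloxy)dimethylsilane
Product: 6 tert-butyldimethyl{[(3E)-4-(4,4,5,5-tetramethyl-1,3,2-dioxaborolan-2-yl)but-3-en-1-yl]oxy}silane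
Conditions: pinacolborane, Cp2Zr(H)Cl (5 mol%), Et3N (10 mol%), 60 °C
Reagents that add atoms: pinacolborane, CC1(C)OBOC1(C)C
Why: Zirconium-catalysed hydroboration of a terminal alkyne is a syn, anti-Markovnikov addition and should give only the (E)-alkenylboronate.

Step 4
Reactants: 4 enol triflate; 6 (E)-alkenylboronate
Product: 7 4-tert-butyl 1-ethyl (2E)-2-methyl-3-[(1E)-4-(TBS-oxy)but-1-en-1-yl]but-2-enedioate
Conditions: PdCl2(dppf) (5 mol%), K3PO4, THF/H2O, 50 °C
Reagents that add atoms: none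
Why: Suzuki–Miyaura coupling proceeds with retention at both sp2 carbons, so the butenyl group replaces OTf cis to CO2Et and the tert-butyl ester stays cis to the methyl group.

Step 5
Reactants: 7 diene diester
Product: 8 tert-butyl (2E,3E)-2-(1-hydroxypropan-2-ylidene)-6-(TBS-oxy)hex-3-enoate
Conditions: DIBAL-H (2.1 equiv), CH2Cl2, −78 °C
Reagents that add atoms: none
Why: DIBAL-H 1,2-reduction should take the ethyl ester in preference to the bulkier tert-butyl ester; the new CH2OH is trans to CO2tBu and cannot lactonise.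

Step 6
Reactants: 8 allylic alcohol
Product: 9 tert-butyl (2E,3E)-6-(TBS-oxy)-2-[1-(TBS-oxy)propan-2-ylidene]hex-3-enoate
Conditions: TBSCl, imidazole, CH2Cl2, rt
Reagents that add atoms: tert-butyldimethylsilyl chloride, CC(C)(C)[Si](C)(C)Cl
Why: Standard silylation of a primary allylic alcohol, which masks the future aldehyde carbon until the last step.

Step 7
Reactants: 9 bis-silyl ether ester
Product: 10 (2E,3E)-6-(TBS-oxy)-2-[1-(TBS-oxy)propan-2-ylidene]hex-3-en-1-ol
Conditions: DIBAL-H (3 equiv), CH2Cl2, −78 to 0 °C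
Reagents that add atoms: none
Why: With excess DIBAL-H at higher temperature the remaining tert-butyl ester is reduced to the primary allylic alcohol, silyl ethers and alkene geometry being untouched.

Step 8
Reactants: 10 dienyl alcohol
Product: 11 (2E,3E)-1-bromo-6-(TBS-oxy)-2-[1-(TBS-oxy)propan-2-ylidene]hex-3-ene
Conditions: CBr4, PPh3, CH2Cl2, 0 °C
Reagents that add atoms: carbon tetrabromide, BrC(Br)(Br)Br
Why: Appel reaction at a primary allylic carbon under neutral conditions; allylic transposition is disfavoured because it would place bromine on a fully substituted carbon.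

Step 9
Reactants: 12 (R)-2-[(PMB-oxy)methyl]oxirane; 13 ethyl 3-oxobutanoate
Product: 14 (5R)-3-acetyl-5-[(PMB-oxy)methyl]oxolan-2-one (C3 epimers)
Conditions: NaOEt, EtOH, 60 °C
Reagents that add atoms: none
Why: Acetoacetic ester alkylation with an epoxide: the enolate opens the terminal CH2 and the alkoxide lactonises with loss of ethoxide, so the C–O bond of the stereocentre is never broken and C5 keeps its configuration.

Step 10
Reactants: 14 acetyl lactone; 11 dienyl bromide
Product: 15 (5R)-3-{(5E)-8-(TBS-oxy)-4-[(Z)-1-(TBS-oxy)propan-2-ylidene]oct-5-enoyl}-5-[(PMB-oxy)methyl]oxolan-2-one (C3 epimers)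
Conditions: NaH, THF, 0 °C; n-BuLi, 0 °C; then 11, −78 to 0 °C
Reagents that add atoms: none
Why: γ-Alkylation of a β-keto ester dianion: the more basic terminal (methyl) carbanion displaces the primary allylic bromide by SN2 while the lactone carbonyl is protected as its enolate.

Step 11
Reactants: 15 diene β-keto lactone
Product: 16 (3R,5R,10R)-3-[(PMB-oxy)methyl]-10-[3-(TBS-oxy)propyl]-9-[(Z)-1-(TBS-oxy)propan-2-ylidene]-2-oxaspiro[4.5]decane-1,6-dione
Conditions: Pd2(dba)3·CHCl3 (5 mol%), DPEphos (12 mol%), PhCO2H (20 mol%), toluene, 60 °C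
Reagents that add atoms: none
Why: Benzoic acid and zerovalent palladium should give a palladium hydride that adds to the less substituted C=C of the diene with H going to the terminal CH (the future first CH2 of the side chain), forming an η3-allyl complex over C10–C9–C(propan-2-ylidene) that the enol carbon of the β-keto lactone attacks at C10 anti to palladium; the closest known reaction types are palladium-hydride hydroalkylation of 1,3-dienes by 1,3-dicarbonyl C–H acids and the intramolecular Tsuji–Trost allylation of β-keto esters. The cyclohexane ring closes in a 6-(enolendo)-exo mode on the allyl terminus (the tether sits on the central allyl carbon, so the alkene stays exocyclic), and attack at the other, fully substituted terminus would need an eight-membered ring. Spiro C5 is controlled by the C3 stereocentre of the lactone, the planar enol being attacked on the face anti to the CH2OPMB group. C10 is controlled by a chair-like transition state in which the CH2CH2CH2OTBS group takes the syn allyl position (it becomes axial and escapes allylic 1,3-strain with the cis CH2OTBS group) and the hydrogen-bonded U-shaped enol places the lactone CH2 axial, which gives the 5,10 relationship of the target; the allyl diastereomers interconvert by η3–η1–η3 shifts at C10 and by reversible hydride addition, so the lower transition state is available (Curtin–Hammett). The step needs C- over O-alkylation (an O-allyl enol ether would re-ionise under the catalyst, so the C-alkylated ketone is the thermodynamic sink) and retention of the tetrasubstituted alkene geometry, which is secured because syn/anti exchange at that terminus would require a σ-palladium species on a fully substituted carbon.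

Step 12
Reactants: 16 spiro keto lactone
Product: 17 (3R,5R,6S,10R)-6-hydroxy-6-methyl-3-[(PMB-oxy)methyl]-10-[3-(TBS-oxy)propyl]-9-[(Z)-1-(TBS-oxy)propan-2-ylidene]-2-oxaspiro[4.5]decan-1-one
Conditions: CeCl3, MeLi, THF, −78 °C
Reagents that add atoms: methyllithium, [Li]C
Why: Organocerium 1,2-addition (weakly basic, so the enolisable ketone is not deprotonated and the lactone is spared); in the chair with the C10 chain axial the axial face of C6 is blocked, so methyl should enter equatorially and the smaller oxygen takes the position syn-diaxial to the chain, giving 6S.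

Step 13
Reactants: 17 hydroxy lactone
Product: 19 (3R,5S,6S,10R)-6-methyl-3-[(PMB-oxy)methyl]-10-[3-(TBS-oxy)propyl]-9-[(Z)-1-(TBS-oxy)propan-2-ylidene]-2-oxaspiro[4.5]decan-6-ol, via lactol 18 (not isolated)
Conditions: DIBAL-H (2.5 equiv), CH2Cl2, −78 °C; then Et3SiH, BF3·OEt2, CH2Cl2, −78 to −40 °C
Reagents that add atoms: none
Why: Lactone-to-lactol reduction followed by ionic hydrogenation of the five-membered oxocarbenium ion (reductive deoxygenation of a lactol); no stereocentre is touched and the C5 descriptor changes from R to S by priority only.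

Step 14
Reactants: 19 PMB ether
Product: 20 (3R,5S,6S,10R)-3-(hydroxymethyl)-6-methyl-10-[3-(TBS-oxy)propyl]-9-[(Z)-1-(TBS-oxy)propan-2-ylidene]-2-oxaspiro[4.5]decan-6-ol
Conditions: DDQ, CH2Cl2/pH 7 buffer, 0 °C
Reagents that add atoms: none
Why: Oxidative cleavage of the electron-rich PMB ether by DDQ, which should leave silyl ethers, the tertiary alcohol and the hindered tetrasubstituted alkene intact.

Step 15
Reactants: 20 primary alcohol
Product: 21 (3R,5S,6S,10R)-6-hydroxy-6-methyl-10-[3-(TBS-oxy)propyl]-9-[(Z)-1-(TBS-oxy)propan-2-ylidene]-2-oxaspiro[4.5]decane-3-carbaldehyde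
Conditions: Dess–Martin periodinane, CH2Cl2, rt
Reagents that add atoms: none
Why: Dess–Martin oxidation converts the primary alcohol to the aldehyde under near-neutral conditions that should not epimerise the α-alkoxy centre C3; the tertiary alcohol cannot be oxidised.

Step 16
Reactants: 21 aldehyde; 22 2-(triphenylphosphoranylidene)propanal
Product: 23 (2E)-3-[(3R,5S,6S,10R)-6-hydroxy-6-methyl-10-[3-(TBS-oxy)propyl]-9-[(Z)-1-(TBS-oxy)propan-2-ylidene]-2-oxaspiro[4.5]decan-3-yl]-2-methylprop-2-enal
Conditions: toluene, 80 °C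
Reagents that add atoms: none
Why: Wittig olefination with a stabilised, α-branched ylide should give the (E)-trisubstituted enal under thermodynamic control of the oxaphosphetane.

Step 17
Reactants: 24 geranyl bromide [(2E)-1-bromo-3,7-dimethylocta-2,6-diene]
Product: 25 diethyl [(2E)-3,7-dimethylocta-2,6-dien-1-yl]phosphonate
Conditions: P(OEt)3, neat, 130 °C
Reagents that add atoms: triethyl phosphite, CCOP(OCC)OCC
Why: Michaelis–Arbuzov reaction at the primary allylic bromide; the existing (E)-trisubstituted alkene is not involved.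

Step 18
Reactants: 23 enal; 25 geranylphosphonate
Product: 26 (3R,5S,6S,10R)-6-methyl-10-[3-(TBS-oxy)propyl]-9-[(Z)-1-(TBS-oxy)propan-2-ylidene]-3-[(1E,3E,5E)-2,6,10-trimethylundeca-1,3,5,9-tetraen-1-yl]-2-oxaspiro[4.5]decan-6-ol
Conditions: 25 (2.5 equiv), KHMDS, THF, −78 °C; then 23, −78 °C to rt
Reagents that add atoms: none
Why: Horner–Wadsworth–Emmons olefination with an allylic phosphonate anion should give the new disubstituted alkene with E geometry and complete the conjugated triene; excess anion covers the free tertiary hydroxyl.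

Step 19
Reactants: 26 bis-silyl ether
Product: 27 (3R,5S,6S,10R)-10-(3-hydroxypropyl)-9-[(Z)-1-hydroxypropan-2-ylidene]-6-methyl-3-[(1E,3E,5E)-2,6,10-trimethylundeca-1,3,5,9-tetraen-1-yl]-2-oxaspiro[4.5]decan-6-ol
Conditions: TBAF, THF, rt
Reagents that add atoms: none
Why: Fluoride desilylation removes both primary TBS ethers without acid, which protects the acid-labile allylic ether at C3 and the triene.

Step 20
Reactants: 27 triol
Product: 28 (2Z)-2-[(3R,5S,6S,10R)-6-hydroxy-10-(3-hydroxypropyl)-6-methyl-3-[(1E,3E,5E)-2,6,10-trimethylundeca-1,3,5,9-tetraen-1-yl]-2-oxaspiro[4.5]decan-9-ylidene]propanal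
Conditions: MnO2, CH2Cl2, rt
Reagents that add atoms: none
Why: MnO2 oxidises only the allylic primary alcohol, leaving the saturated primary and the tertiary hydroxyl groups, and should not change the alkene geometry fixed in step 4.

**Compound list**

1 | ethyl propanoate | CCC(=O)OCC | starting material
2 | di-tert-butyl oxalate | CC(C)(C)OC(=O)C(=O)OC(C)(C)C | starting material
3 | 4-tert-butyl 1-ethyl 2-methyl-3-oxobutanedioate (racemic, enolisable) | CCOC(=O)C(C)C(=O)C(=O)OC(C)(C)C | intermediate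
4 | 4-tert-butyl 1-ethyl (2Z)-2-methyl-3-(trifluoromethanesulfonyloxy)but-2-enedioate | CCOC(=O)/C(C)=C(\OS(=O)(=O)C(F)(F)F)C(=O)OC(C)(C)C | intermediate
5 | tert-butyl(but-3-yn-1-yloxy)dimethylsilane | C#CCCO[Si](C)(C)C(C)(C)C | starting material
6 | tert-butyldimethyl{[(3E)-4-(4,4,5,5-tetramethyl-1,3,2-dioxaborolan-2-yl)but-3-en-1-yl]oxy}silane | CC(C)(C)[Si](C)(C)OCC/C=C/B1OC(C)(C)C(C)(C)O1 | intermediate
7 | 4-tert-butyl 1-ethyl (2E)-2-methyl-3-[(1E)-4-(TBS-oxy)but-1-en-1-yl]but-2-enedioate | CCOC(=O)/C(C)=C(\C=C\CCO[Si](C)(C)C(C)(C)C)C(=O)OC(C)(C)C | intermediate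
8 | tert-butyl (2E,3E)-2-(1-hydroxypropan-2-ylidene)-6-(TBS-oxy)hex-3-enoate | OC/C(C)=C(\C=C\CCO[Si](C)(C)C(C)(C)C)C(=O)OC(C)(C)C | intermediate
9 | tert-butyl (2E,3E)-6-(TBS-oxy)-2-[1-(TBS-oxy)propan-2-ylidene]hex-3-enoate | CC(C)(C)[Si](C)(C)OC/C(C)=C(\C=C\CCO[Si](C)(C)C(C)(C)C)C(=O)OC(C)(C)C | intermediate
10 | (2E,3E)-6-(TBS-oxy)-2-[1-(TBS-oxy)propan-2-ylidene]hex-3-en-1-ol | CC(C)(C)[Si](C)(C)OC/C(C)=C(\C=C\CCO[Si](C)(C)C(C)(C)C)CO | intermediate
11 | (2E,3E)-1-bromo-6-(TBS-oxy)-2-[1-(TBS-oxy)propan-2-ylidene]hex-3-ene | CC(C)(C)[Si](C)(C)OC/C(C)=C(\C=C\CCO[Si](C)(C)C(C)(C)C)CBr | intermediate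
12 | (R)-2-[(4-methoxybenzyloxy)methyl]oxirane | COc1ccc(COC[C@H]2CO2)cc1 | starting material
13 | ethyl 3-oxobutanoate | CCOC(=O)CC(C)=O | starting material
14 | (5R)-3-acetyl-5-[(PMB-oxy)methyl]oxolan-2-one (C3 epimers) | COc1ccc(COC[C@H]2CC(C(C)=O)C(=O)O2)cc1 | intermediate
15 | (5R)-3-{(5E)-8-(TBS-oxy)-4-[(Z)-1-(TBS-oxy)propan-2-ylidene]oct-5-enoyl}-5-[(PMB-oxy)methyl]oxolan-2-one (C3 epimers) | COc1ccc(COC[C@H]2CC(C(=O)CC/C(/C=C/CCO[Si](C)(C)C(C)(C)C)=C(\C)CO[Si](C)(C)C(C)(C)C)C(=O)O2)cc1 | intermediate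
16 | (3R,5R,10R)-3-[(PMB-oxy)methyl]-10-[3-(TBS-oxy)propyl]-9-[(Z)-1-(TBS-oxy)propan-2-ylidene]-2-oxaspiro[4.5]decane-1,6-dione | COc1ccc(COC[C@H]2C[C@@]3(C(=O)O2)[C@H](CCCO[Si](C)(C)C(C)(C)C)/C(=C(/C)CO[Si](C)(C)C(C)(C)C)CCC3=O)cc1 | intermediate
17 | (3R,5R,6S,10R)-6-hydroxy-6-methyl-3-[(PMB-oxy)methyl]-10-[3-(TBS-oxy)propyl]-9-[(Z)-1-(TBS-oxy)propan-2-ylidene]-2-oxaspiro[4.5]decan-1-one | COc1ccc(COC[C@H]2C[C@@]3(C(=O)O2)[C@H](CCCO[Si](C)(C)C(C)(C)C)/C(=C(/C)CO[Si](C)(C)C(C)(C)C)CC[C@]3(C)O)cc1 | intermediate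
18 | (3R,5R,6S,10R)-6-methyl-3-[(PMB-oxy)methyl]-10-[3-(TBS-oxy)propyl]-9-[(Z)-1-(TBS-oxy)propan-2-ylidene]-2-oxaspiro[4.5]decane-1,6-diol (lactol, C1 anomers) | COc1ccc(COC[C@H]2C[C@@]3(C(O)O2)[C@H](CCCO[Si](C)(C)C(C)(C)C)/C(=C(/C)CO[Si](C)(C)C(C)(C)C)CC[C@]3(C)O)cc1 | intermediate
19 | (3R,5S,6S,10R)-6-methyl-3-[(PMB-oxy)methyl]-10-[3-(TBS-oxy)propyl]-9-[(Z)-1-(TBS-oxy)propan-2-ylidene]-2-oxaspiro[4.5]decan-6-ol | COc1ccc(COC[C@H]2C[C@@]3(CO2)[C@H](CCCO[Si](C)(C)C(C)(C)C)/C(=C(/C)CO[Si](C)(C)C(C)(C)C)CC[C@]3(C)O)cc1 | intermediate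
20 | (3R,5S,6S,10R)-3-(hydroxymethyl)-6-methyl-10-[3-(TBS-oxy)propyl]-9-[(Z)-1-(TBS-oxy)propan-2-ylidene]-2-oxaspiro[4.5]decan-6-ol | OC[C@H]1C[C@@]2(CO1)[C@H](CCCO[Si](C)(C)C(C)(C)C)/C(=C(/C)CO[Si](C)(C)C(C)(C)C)CC[C@]2(C)O | intermediate
21 | (3R,5S,6S,10R)-6-hydroxy-6-methyl-10-[3-(TBS-oxy)propyl]-9-[(Z)-1-(TBS-oxy)propan-2-ylidene]-2-oxaspiro[4.5]decane-3-carbaldehyde | O=C[C@H]1C[C@@]2(CO1)[C@H](CCCO[Si](C)(C)C(C)(C)C)/C(=C(/C)CO[Si](C)(C)C(C)(C)C)CC[C@]2(C)O | intermediate
22 | 2-(triphenylphosphoranylidene)propanal | CC(C=O)=P(c1ccccc1)(c1ccccc1)c1ccccc1 | starting material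
23 | (2E)-3-[(3R,5S,6S,10R)-6-hydroxy-6-methyl-10-[3-(TBS-oxy)propyl]-9-[(Z)-1-(TBS-oxy)propan-2-ylidene]-2-oxaspiro[4.5]decan-3-yl]-2-methylprop-2-enal | O=C/C(C)=C/[C@H]1C[C@@]2(CO1)[C@H](CCCO[Si](C)(C)C(C)(C)C)/C(=C(/C)CO[Si](C)(C)C(C)(C)C)CC[C@]2(C)O | intermediate
24 | geranyl bromide, (2E)-1-bromo-3,7-dimethylocta-2,6-diene | CC(C)=CCC/C(C)=C/CBr | starting material
25 | diethyl [(2E)-3,7-dimethylocta-2,6-dien-1-yl]phosphonate | CCOP(=O)(C/C=C(\C)CCC=C(C)C)OCC | intermediate
26 | (3R,5S,6S,10R)-6-methyl-10-[3-(TBS-oxy)propyl]-9-[(Z)-1-(TBS-oxy)propan-2-ylidene]-3-[(1E,3E,5E)-2,6,10-trimethylundeca-1,3,5,9-tetraen-1-yl]-2-oxaspiro[4.5]decan-6-ol | CC(C)=CCC/C(C)=C/C=C/C(C)=C/[C@H]1C[C@@]2(CO1)[C@H](CCCO[Si](C)(C)C(C)(C)C)/C(=C(/C)CO[Si](C)(C)C(C)(C)C)CC[C@]2(C)O | intermediate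
27 | (3R,5S,6S,10R)-10-(3-hydroxypropyl)-9-[(Z)-1-hydroxypropan-2-ylidene]-6-methyl-3-[(1E,3E,5E)-2,6,10-trimethylundeca-1,3,5,9-tetraen-1-yl]-2-oxaspiro[4.5]decan-6-ol | CC(C)=CCC/C(C)=C/C=C/C(C)=C/[C@H]1C[C@@]2(CO1)[C@H](CCCO)/C(=C(/C)CO)CC[C@]2(C)O | intermediate
28 | (2Z)-2-[(3R,5S,6S,10R)-6-hydroxy-10-(3-hydroxypropyl)-6-methyl-3-[(1E,3E,5E)-2,6,10-trimethylundeca-1,3,5,9-tetraen-1-yl]-2-oxaspiro[4.5]decan-9-ylidene]propanal | CC(C)=CCC/C(C)=C/C=C/C(C)=C/[C@H]1C[C@@]2(CO1)[C@H](CCCO)/C(=C(/C)C=O)CC[C@]2(C)O | target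

**Step count and risks**

Total steps: 20. Longest linear sequence: 17 steps (1, 2, 4–8, 10–16, 18–20).

Steps most likely to fail:

Step 11. Palladium-hydride isomerisation of the diene may outrun hydropalladation and cyclisation of the hindered diene, and facial selectivity at C10 may be low. The fallback sets out from 15 and activates the diene with a stoichiometric electrophile instead of a metal hydride. N-(Phenylseleno)phthalimide with catalytic ZnI2 (CH2Cl2, 0 °C) should form a seleniranium ion on the disubstituted alkene, which the enol carbon opens at the allylic C10 in anti fashion (a selenium-induced carbocyclisation of an alkenyl 1,3-dicarbonyl compound; any O-cyclised enol ether should isomerise to the C-cyclised ketone under the Lewis acid). This gives the phenylselanyl spiro keto lactone F1. Reduction with Bu3SnH and AIBN (toluene, 80 °C) removes selenium and comes back to the route at 16.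

Step 12. Facial selectivity of the methyl addition may be poor (axial instead of equatorial attack), or the ketone may be enolised. The fallback sets out from 16 and delivers oxygen, not carbon, to the incoming face. Takai–Lombardo methylenation (Zn, CH2Br2, TiCl4, THF), which is ketone-selective and spares the lactone, gives the 6-methylidene spiro lactone F2. Mukaiyama hydration (Mn(dpm)3, PhSiH3, O2, iPrOH) of the 1,1-disubstituted alkene, which should react faster than the tetrasubstituted one, then installs the tertiary alcohol with the C6 configuration complementary to direct methyl addition and comes back at 17.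

Step 13. Under BF3·OEt2 the tertiary alcohol or the allylic silyl ether may ionise, or the PMB group may be lost; DIBAL-H may also over-reduce the lactone. The fallback sets out from 17 and closes the oxolane under basic conditions. LiBH4 (THF/MeOH) reduces the lactone fully to the ring-opened triol F3. TsCl in pyridine should sulfonylate the primary hydroxyl selectively to give the monotosylate F4. NaH (THF) then closes the oxolane by 5-exo-tet Williamson etherification from the secondary alkoxide, whose C–O bond is not broken, so C3 keeps its configuration; the route is rejoined at 19.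

Further compounds
F1 | step 11 | (3R,5R,10R)-3-[(PMB-oxy)methyl]-10-[(1R)-1-(phenylselanyl)-3-(TBS-oxy)propyl]-9-[(Z)-1-(TBS-oxy)propan-2-ylidene]-2-oxaspiro[4.5]decane-1,6-dione | COc1ccc(COC[C@H]2C[C@@]3(C(=O)O2)[C@H]([C@H]([Se]c4ccccc4)CCO[Si](C)(C)C(C)(C)C)/C(=C(/C)CO[Si](C)(C)C(C)(C)C)CCC3=O)cc1
F2 | step 12 | (3R,5R,10R)-6-methylidene-3-[(PMB-oxy)methyl]-10-[3-(TBS-oxy)propyl]-9-[(Z)-1-(TBS-oxy)propan-2-ylidene]-2-oxaspiro[4.5]decan-1-one | COc1ccc(COC[C@H]2C[C@@]3(C(=O)O2)[C@H](CCCO[Si](C)(C)C(C)(C)C)/C(=C(/C)CO[Si](C)(C)C(C)(C)C)CCC3=C)cc1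
F3 | step 13 | (1S,2S,3R)-2-(hydroxymethyl)-2-[(2R)-2-hydroxy-3-(PMB-oxy)propyl]-1-methyl-3-[3-(TBS-oxy)propyl]-4-[(Z)-1-(TBS-oxy)propan-2-ylidene]cyclohexan-1-ol | COc1ccc(COC[C@H](O)C[C@@]2(CO)[C@H](CCCO[Si](C)(C)C(C)(C)C)/C(=C(/C)CO[Si](C)(C)C(C)(C)C)CC[C@]2(C)O)cc1
F4 | step 13 | primary 4-methylbenzenesulfonate of F3 (tosyloxymethyl on the quaternary ring carbon) | COc1ccc(COC[C@H](O)C[C@@]2(COS(=O)(=O)c3ccc(C)cc3)[C@H](CCCO[Si](C)(C)C(C)(C)C)/C(=C(/C)CO[Si](C)(C)C(C)(C)C)CC[C@]2(C)O)cc1
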